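## Retrosynthetic overview

1. Ring C is closed last: the O1–C2 ether bond comes from an intramolecular Mitsunobu reaction of an acyclic (2S)-2-aryl-2,3-dihydroxy-1-(2,4,6-trihydroxyphenyl)propan-1-one.
2. C4–C4a comes from adding lithiated tris-MOM phloroglucinol (ring A, bought) to an α-quaternary 2-aryl-glyceraldehyde, followed by oxidation.
3. That aldehyde is the glycol-cleavage product of an (S)-glycerate acetonide adduct. Before it is excised, the bought dioxolane stereocentre steers a chelation-controlled hydroxymethyl-anion addition to the aryl ketone and so sets C3.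
4. The aryl ketone is ring B aryllithium plus the glycerate ester (Weinreb acylation). The ring B bromide comes from 2-bromo-5-methoxyphenol; its aryl–prenyl bond is made by an aromatic Claisen ([3,3]) rearrangement of the 1,1-dimethylallyl ether (key step), then O-methylation.
5. Ring order: rings A and B are bought benzene rings; ring C is the only ring formed, in the final step.

Assumption: the allyl carbonate of step 1 and the alkoxymethylstannane of step 4 are bought as catalogue reagents; short-lived organolithiums are numbered as non-isolated intermediates.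

## Route

Step 1
Reactants: 1 2-bromo-5-methoxyphenol; 2 tert-butyl 2-methylbut-3-en-2-yl carbonate
Product: 3 1-bromo-4-methoxy-2-[(2-methylbut-3-en-2-yl)oxy]benzene
Conditions: Pd(PPh3)4 (5 mol%), 4 Å MS, THF, 0 °C
Reagents that add atoms: none
Why: Tsuji–Trost O-allylation in which zerovalent palladium ionises the tertiary carbonate and the phenoxide attacks the more substituted allyl terminus under kinetic control at 0 °C, giving the 1,1-dimethylallyl ether while the aryl bromide is left alone at this temperature.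

Step 2
Reactants: 3 1-bromo-4-methoxy-2-[(2-methylbut-3-en-2-yl)oxy]benzene
Product: 5 1-bromo-2,4-dimethoxy-3-(3-methylbut-2-en-1-yl)benzene, via ortho-prenylphenol 4 (not isolated)
Conditions: DMF, 150 °C; then K2CO3, MeI, rt
Reagents that add atoms: iodomethane, SMILES CI
Why: aromatic Claisen ([3,3]-sigmatropic) rearrangement in which, with one ortho position blocked by Br, the allyl unit can only be delivered to the free carbon between the two oxygens with allylic transposition (1,1-dimethylallyl ether to C-prenyl), and the hindered phenol formed is capped in the same pot by Williamson methylation.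

Step 3
Reactants: 5 1-bromo-2,4-dimethoxy-3-(3-methylbut-2-en-1-yl)benzene; 6 methyl (4S)-2,2-dimethyl-1,3-dioxolane-4-carboxylate; 7 N,O-dimethylhydroxylamine hydrochloride
Product: 10 [2,4-dimethoxy-3-(3-methylbut-2-en-1-yl)phenyl][(4S)-2,2-dimethyl-1,3-dioxolan-4-yl]methanone, via Weinreb amide 8 (not isolated), via aryllithium 9 (not isolated)
Conditions: 6, 7, i-PrMgCl, THF, −20 °C; separately 5, n-BuLi, THF, −78 °C; combine at −78 → 0 °C; aq NH4Cl
Reagents that add atoms: none
Why: one-pot Weinreb ketone synthesis in which the magnesium amide turns the ester into the N-methoxy-N-methylamide and the aryllithium from Br–Li exchange adds only once because the chelated tetrahedral intermediate survives until the quench, so the bought (4S) centre is never exposed to base as an enolisable ketone.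

Step 4
Reactants: 10 [2,4-dimethoxy-3-(3-methylbut-2-en-1-yl)phenyl][(4S)-2,2-dimethyl-1,3-dioxolan-4-yl]methanone; 11 tributyl[(methoxymethoxy)methyl]stannane
Product: 13 (1S)-1-[2,4-dimethoxy-3-(3-methylbut-2-en-1-yl)phenyl]-1-[(4S)-2,2-dimethyl-1,3-dioxolan-4-yl]-2-(methoxymethoxy)ethan-1-ol, via alkoxymethyllithium 12 (not isolated)
Conditions: 11, n-BuLi, THF, −78 °C; then 10 precomplexed with MgBr2·OEt2, CH2Cl2, −78 °C; aq NH4Cl
Reagents that add atoms: none
Why: chelation-controlled 1,2-addition (Cram cyclic model) of the tin–lithium-exchange-derived hydroxymethyl anion equivalent, in which magnesium bridges the ketone oxygen and the dioxolane oxygen on C4 so that the ring CH2 shields one face and attack anti to it sets the new carbinol centre as S (the arrangement of C3 in the target) under control of the bought (4S) centre.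

Step 5
Reactants: 13 (1S)-1-[2,4-dimethoxy-3-(3-methylbut-2-en-1-yl)phenyl]-1-[(4S)-2,2-dimethyl-1,3-dioxolan-4-yl]-2-(methoxymethoxy)ethan-1-ol
Product: 14 (4S)-4-{(1S)-1-[2,4-dimethoxy-3-(3-methylbut-2-en-1-yl)phenyl]-1,2-bis(methoxymethoxy)ethyl}-2,2-dimethyl-1,3-dioxolane
Conditions: MOMCl, i-Pr2NEt, n-Bu4NI (cat.), ClCH2CH2Cl, 60 °C
Reagents that add atoms: chloromethyl methyl ether, SMILES COCCl
Why: iodide-assisted MOM etherification of the hindered tertiary alcohol, done so that no free 1,2,3-triol (which periodate would cut on the wrong side) can arise when the acetonide is opened; no stereocentre is touched.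

Step 6
Reactants: 14 (4S)-4-{(1S)-1-[2,4-dimethoxy-3-(3-methylbut-2-en-1-yl)phenyl]-1,2-bis(methoxymethoxy)ethyl}-2,2-dimethyl-1,3-dioxolane
Product: 15 (2S)-2-[2,4-dimethoxy-3-(3-methylbut-2-en-1-yl)phenyl]-2,3-bis(methoxymethoxy)propanal
Conditions: H5IO6, EtOAc, rt
Reagents that add atoms: none
Why: periodic acid hydrolyses the terminal acetonide and cleaves the freed 1,2-diol in one operation (Malaprade glycol cleavage), turning the controlling dioxolane carbon into the aldehyde carbon (future C4) of a non-enolisable α-quaternary aldehyde, so the (S) centre cannot epimerise.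

Step 7
Reactants: 16 phloroglucinol
Product: 17 1,3,5-tris(methoxymethoxy)benzene
Conditions: MOMCl, i-Pr2NEt, CH2Cl2, 0 °C → rt
Reagents that add atoms: chloromethyl methyl ether, SMILES COCCl
Why: threefold O-alkylation of the phenols with the reactive α-chloro ether under amine base, installing the groups that later direct ortho-lithiation.

Step 8
Reactants: 15 (2S)-2-[2,4-dimethoxy-3-(3-methylbut-2-en-1-yl)phenyl]-2,3-bis(methoxymethoxy)propanal; 17 1,3,5-tris(methoxymethoxy)benzene
Product: 19 (1RS,2S)-2-[2,4-dimethoxy-3-(3-methylbut-2-en-1-yl)phenyl]-2,3-bis(methoxymethoxy)-1-[2,4,6-tris(methoxymethoxy)phenyl]propan-1-ol, via aryllithium 18 (not isolated)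
Conditions: 17, n-BuLi, TMEDA, THF, 0 °C; then 15, −78 → 0 °C; aq NH4Cl
Reagents that add atoms: none
Why: directed ortho-metalation between two OMOM groups (all three ring CH are equivalent) followed by 1,2-addition to the aldehyde, which has no α-hydrogen and so can only add; the new carbinol centre forms as a mixture that is erased in the next step.

Step 9
Reactants: 19 (1RS,2S)-2-[2,4-dimethoxy-3-(3-methylbut-2-en-1-yl)phenyl]-2,3-bis(methoxymethoxy)-1-[2,4,6-tris(methoxymethoxy)phenyl]propan-1-ol
Product: 20 (2S)-2-[2,4-dimethoxy-3-(3-methylbut-2-en-1-yl)phenyl]-2,3-bis(methoxymethoxy)-1-[2,4,6-tris(methoxymethoxy)phenyl]propan-1-one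
Conditions: Dess–Martin periodinane, CH2Cl2, rt
Reagents that add atoms: none
Why: Dess–Martin oxidation of the benzylic secondary alcohol to the aryl ketone (C4) under near-neutral conditions that leave the prenyl alkene, the MOM acetals and the quaternary (S) centre untouched.

Step 10
Reactants: 20 (2S)-2-[2,4-dimethoxy-3-(3-methylbut-2-en-1-yl)phenyl]-2,3-bis(methoxymethoxy)-1-[2,4,6-tris(methoxymethoxy)phenyl]propan-1-one
Product: 21 (2S)-2-[2,4-dimethoxy-3-(3-methylbut-2-en-1-yl)phenyl]-2,3-dihydroxy-1-(2,4,6-trihydroxyphenyl)propan-1-one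
Conditions: conc. HCl, MeOH, 45 °C
Reagents that add atoms: none
Why: acid-catalysed acetal exchange with methanol removes all five MOM groups (aryl ones quickly, the two aliphatic ones on warming), while the prenyl group has no free ortho-hydroxyl to cyclise onto and the tertiary carbinol, being α to the ketone, does not ionise and keeps its configuration.

Step 11
Reactants: 21 (2S)-2-[2,4-dimethoxy-3-(3-methylbut-2-en-1-yl)phenyl]-2,3-dihydroxy-1-(2,4,6-trihydroxyphenyl)propan-1-one
Product: 22 (3S)-3-[2,4-dimethoxy-3-(3-methylbut-2-en-1-yl)phenyl]-3,5,7-trihydroxy-2,3-dihydro-4H-chromen-4-one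
Conditions: PPh3, DIAD, THF (0.01 M), 0 °C → rt
Reagents that add atoms: none
Why: intramolecular Mitsunobu etherification in which the primary alcohol is activated as its oxyphosphonium ion and displaced by the acidic ortho-phenol in a 6-exo-tet closure (a transient terminal epoxide would open at CH2 to the same product), so no bond to C3 is made or broken and the (S) configuration is retained.

## Compound list

1 | 2-bromo-5-methoxyphenol | COc1ccc(Br)c(O)c1 | starting material
2 | tert-butyl 2-methylbut-3-en-2-yl carbonate | CC(C)(C)OC(=O)OC(C)(C)C=C | starting material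
3 | 1-bromo-4-methoxy-2-[(2-methylbut-3-en-2-yl)oxy]benzene | COc1ccc(Br)c(OC(C)(C)C=C)c1 | intermediate
4 | 6-bromo-3-methoxy-2-(3-methylbut-2-en-1-yl)phenol | COc1ccc(Br)c(O)c1CC=C(C)C | intermediate
5 | 1-bromo-2,4-dimethoxy-3-(3-methylbut-2-en-1-yl)benzene | COc1ccc(Br)c(OC)c1CC=C(C)C | intermediate
6 | methyl (4S)-2,2-dimethyl-1,3-dioxolane-4-carboxylate | COC(=O)[C@@H]1COC(C)(C)O1 | starting material
7 | N,O-dimethylhydroxylamine hydrochloride | CNOC.Cl | starting material
8 | (4S)-N-methoxy-N,2,2-trimethyl-1,3-dioxolane-4-carboxamide | CON(C)C(=O)[C@@H]1COC(C)(C)O1 | intermediate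
9 | [2,4-dimethoxy-3-(3-methylbut-2-en-1-yl)phenyl]lithium | [Li]c1ccc(OC)c(CC=C(C)C)c1OC | intermediate
10 | [2,4-dimethoxy-3-(3-methylbut-2-en-1-yl)phenyl][(4S)-2,2-dimethyl-1,3-dioxolan-4-yl]methanone | COc1ccc(C(=O)[C@@H]2COC(C)(C)O2)c(OC)c1CC=C(C)C | intermediate
11 | tributyl[(methoxymethoxy)methyl]stannane | CCCC[Sn](CCCC)(CCCC)COCOC | starting material
12 | [(methoxymethoxy)methyl]lithium | [Li]COCOC | intermediate
13 | (1S)-1-[2,4-dimethoxy-3-(3-methylbut-2-en-1-yl)phenyl]-1-[(4S)-2,2-dimethyl-1,3-dioxolan-4-yl]-2-(methoxymethoxy)ethan-1-ol | COc1ccc([C@](O)(COCOC)[C@@H]2COC(C)(C)O2)c(OC)c1CC=C(C)C | intermediate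
14 | (4S)-4-{(1S)-1-[2,4-dimethoxy-3-(3-methylbut-2-en-1-yl)phenyl]-1,2-bis(methoxymethoxy)ethyl}-2,2-dimethyl-1,3-dioxolane | COc1ccc([C@](OCOC)(COCOC)[C@@H]2COC(C)(C)O2)c(OC)c1CC=C(C)C | intermediate
15 | (2S)-2-[2,4-dimethoxy-3-(3-methylbut-2-en-1-yl)phenyl]-2,3-bis(methoxymethoxy)propanal | COc1ccc([C@](OCOC)(COCOC)C=O)c(OC)c1CC=C(C)C | intermediate
16 | phloroglucinol (benzene-1,3,5-triol) | Oc1cc(O)cc(O)c1 | starting material
17 | 1,3,5-tris(methoxymethoxy)benzene | COCOc1cc(OCOC)cc(OCOC)c1 | intermediate
18 | [2,4,6-tris(methoxymethoxy)phenyl]lithium | [Li]c1c(OCOC)cc(OCOC)cc1OCOC | intermediate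
19 | (1RS,2S)-2-[2,4-dimethoxy-3-(3-methylbut-2-en-1-yl)phenyl]-2,3-bis(methoxymethoxy)-1-[2,4,6-tris(methoxymethoxy)phenyl]propan-1-ol | COc1ccc([C@](OCOC)(COCOC)C(O)c2c(OCOC)cc(OCOC)cc2OCOC)c(OC)c1CC=C(C)C | intermediate
20 | (2S)-2-[2,4-dimethoxy-3-(3-methylbut-2-en-1-yl)phenyl]-2,3-bis(methoxymethoxy)-1-[2,4,6-tris(methoxymethoxy)phenyl]propan-1-one | COc1ccc([C@](OCOC)(COCOC)C(=O)c2c(OCOC)cc(OCOC)cc2OCOC)c(OC)c1CC=C(C)C | intermediate
21 | (2S)-2-[2,4-dimethoxy-3-(3-methylbut-2-en-1-yl)phenyl]-2,3-dihydroxy-1-(2,4,6-trihydroxyphenyl)propan-1-one | COc1ccc([C@](O)(CO)C(=O)c2c(O)cc(O)cc2O)c(OC)c1CC=C(C)C | intermediate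
22 | (3S)-3-[2,4-dimethoxy-3-(3-methylbut-2-en-1-yl)phenyl]-3,5,7-trihydroxy-2,3-dihydro-4H-chromen-4-one | COc1ccc([C@]2(O)COc3cc(O)cc(O)c3C2=O)c(OC)c1CC=C(C)C | target

## Step count and risks

Total step count: 11. Longest linear sequence: 10 steps (steps 1–6, then 8–11); step 7 is a one-step side branch.

Steps most likely to fail:

Step 4 (sense and level of facial selectivity; competing enolisation of ketone 10 by the basic α-alkoxymethyllithium). The fallback sets out from 10 and comes back at 14, and changes the nucleophile class to a silicon-based hydroxymethyl anion equivalent. The true Grignard reagent (isopropoxydimethylsilyl)methylmagnesium chloride (THF, 0 °C) is much less basic and chelates through its own magnesium. It gives the β-hydroxysilane (1R)-1-[2,4-dimethoxy-3-(3-methylbut-2-en-1-yl)phenyl]-1-[(4S)-2,2-dimethyl-1,3-dioxolan-4-yl]-2-[dimethyl(propan-2-yloxy)silyl]ethan-1-ol F1, which has the same spatial arrangement as 13 (the descriptor changes only because Si outranks O). Tamao oxidation (H2O2, KF, KHCO3, MeOH–THF, rt) converts C–Si into C–OH and gives the diol (1S)-1-[2,4-dimethoxy-3-(3-methylbut-2-en-1-yl)phenyl]-1-[(4S)-2,2-dimethyl-1,3-dioxolan-4-yl]ethane-1,2-diol F2. Double MOM protection (MOMCl, i-Pr2NEt, n-Bu4NI, 60 °C) then gives 14.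

Step 11 (Mitsunobu closure in the presence of three free phenols and a tertiary alcohol). The fallback sets out from 21 and comes back at 22: a leaving group is installed first and the ring is closed under base. Appel bromination (PPh3, CBr4, CH2Cl2, 0 °C) of the only primary alcohol gives (2R)-3-bromo-2-[2,4-dimethoxy-3-(3-methylbut-2-en-1-yl)phenyl]-2-hydroxy-1-(2,4,6-trihydroxyphenyl)propan-1-one F3 (R only through CIP ranking; the arrangement at the carbinol is unchanged). K2CO3 in DMF at rt then forms the O1–C2 bond by Williamson etherification, either directly or through the terminal epoxide; both paths converge on 22 without touching C3.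

Step 1 (branched versus linear ether; possible insertion of palladium into the C–Br bond). The fallback sets out from 1 and comes back at 3, building the tertiary ether without palladium. O-Alkylation of 1 with 3-chloro-3-methylbut-1-yne (K2CO3, KI, CuI cat., acetone, 50 °C) gives 1-bromo-4-methoxy-2-[(2-methylbut-3-yn-2-yl)oxy]benzene F4. Semihydrogenation (H2 1 atm, Pd/CaCO3 poisoned with Pb(OAc)2, quinoline, EtOAc) then gives 3, which enters the Claisen step as before.

## Further compounds

F1 | step 4 | (1R)-1-[2,4-dimethoxy-3-(3-methylbut-2-en-1-yl)phenyl]-1-[(4S)-2,2-dimethyl-1,3-dioxolan-4-yl]-2-[dimethyl(propan-2-yloxy)silyl]ethan-1-ol | COc1ccc([C@](O)(C[Si](C)(C)OC(C)C)[C@@H]2COC(C)(C)O2)c(OC)c1CC=C(C)C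
F2 | step 4 | (1S)-1-[2,4-dimethoxy-3-(3-methylbut-2-en-1-yl)phenyl]-1-[(4S)-2,2-dimethyl-1,3-dioxolan-4-yl]ethane-1,2-diol | COc1ccc([C@](O)(CO)[C@@H]2COC(C)(C)O2)c(OC)c1CC=C(C)C
F3 | step 11 | (2R)-3-bromo-2-[2,4-dimethoxy-3-(3-methylbut-2-en-1-yl)phenyl]-2-hydroxy-1-(2,4,6-trihydroxyphenyl)propan-1-one | COc1ccc([C@](O)(CBr)C(=O)c2c(O)cc(O)cc2O)c(OC)c1CC=C(C)C
F4 | step 1 | 1-bromo-4-methoxy-2-[(2-methylbut-3-yn-2-yl)oxy]benzene | COc1ccc(Br)c(OC(C)(C)C#C)c1
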